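**Retrosynthetic overview**
1. The target comes from the trans β-aroyl lactone 30 by a late catalyst-controlled ketone reduction and removal of one silyl and two benzyl groups.
2. The strategy rests on the γ-butyrolactone ring (O1–C2(=O)–C3–C4–C5): C5 is an unsubstituted OCH2 on C4, and C4 is alpha to the exocyclic aryl carbinol carbon. With that carbon held as an aryl ketone, C4–C5 and O1–C2 are cut together, back to formaldehyde and γ-keto ester 27.
3. 27 comes from dihydrobenzofuran-5-carbaldehyde 19 by Stobbe condensation, rhodium-catalysed asymmetric hydrogenation (sets lactone C3), Weinreb amide formation and aryl Grignard addition.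
4. The dihydrobenzofuran ring is formed first: O1–C2 by acid-mediated closure of a phenol onto a para-alkoxybenzylic carbinol (trans), C2–C3 by an Evans syn-aldol of an arylacetyl oxazolidinone with O-benzylvanillin (sets C3).
5. The arylacetic acid comes from 4-bromo-2-methoxyphenol (O-allylation, Claisen rearrangement, oxidative cleavage); the bromine later becomes the formyl group. Ring order: dihydrobenzofuran (step 8), then lactone (step 15).

Key step: step 15

Assumption: the (S,S) antipode of Et-DuPHOS is taken to deliver the (R)-succinate in step 12, by analogy with other β-aryl itaconate half-esters; if the opposite sense is found, the (R,R) ligand is used.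

Abbreviation in names: DBF = (2S,3R)-2-[4-(benzyloxy)-3-methoxyphenyl]-3-{[(tert-butyldimethylsilyl)oxy]methyl}-7-methoxy-2,3-dihydro-1-benzofuran-5-yl; TBS = tert-butyldimethylsilyl.

**Step 1**
Reactants: 1 4-bromo-2-methoxyphenol; 2 allyl bromide
Product: 3 1-(allyloxy)-4-bromo-2-methoxybenzene
Conditions: K2CO3, acetone, reflux
Reagents that add atoms: none
Why: Williamson ether synthesis, the phenoxide displacing bromide from the allylic halide by SN2.

**Step 2**
Reactants: 3 1-(allyloxy)-4-bromo-2-methoxybenzene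
Product: 4 2-allyl-4-bromo-6-methoxyphenol
Conditions: N,N-diethylaniline, 195 °C
Reagents that add atoms: none
Why: Aromatic Claisen rearrangement ([3,3]-sigmatropic shift then tautomerisation), which can deliver the allyl group only to the single free ortho carbon because the other ortho position carries the methoxy group.

**Step 3**
Reactants: 4 2-allyl-4-bromo-6-methoxyphenol
Product: 5 1-allyl-5-bromo-3-methoxy-2-(methoxymethoxy)benzene
Conditions: MOMCl, iPr2NEt, CH2Cl2, 0 °C → rt
Reagents that add atoms: chloromethyl methyl ether, COCCl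
Why: O-alkylation of the phenol with the reactive α-chloro ether gives an acetal-type ether that should survive the enolate and hydride steps and come off in acid.

**Step 4**
Reactants: 5 1-allyl-5-bromo-3-methoxy-2-(methoxymethoxy)benzene
Product: 7 2-[5-bromo-3-methoxy-2-(methoxymethoxy)phenyl]acetic acid, via arylacetaldehyde 6 (not isolated)
Conditions: O3, MeCN/H2O (9:1), 0 °C, to alkene end-point; then NaClO2, NaH2PO4, 0 °C → rt
Reagents that add atoms: ozone, [O-][O+]=O; sodium chlorite, [Na+].[O-]Cl=O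
Why: Telescoped ozonolysis–Pinnick oxidation, in which the terminal alkene is cleaved far faster than the bromo-deactivated ring is attacked, water converts the carbonyl oxide directly to the aldehyde and hydrogen peroxide, and chlorite takes the aldehyde to the acid while the peroxide scavenges hypochlorite.

**Step 5**
Reactants: 7 2-[5-bromo-3-methoxy-2-(methoxymethoxy)phenyl]acetic acid; 8 (S)-4-benzyl-1,3-oxazolidin-2-one
Product: 10 (S)-4-benzyl-3-{2-[5-bromo-3-methoxy-2-(methoxymethoxy)phenyl]acetyl}-1,3-oxazolidin-2-one, via mixed pivalic anhydride 9 (not isolated)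
Conditions: PivCl, Et3N, THF, −20 °C; then 8, LiCl, rt
Reagents that add atoms: none
Why: N-acylation of the oxazolidinone through the mixed anhydride, attack occurring at the less hindered arylacetyl carbonyl under LiCl/Et3N activation.

**Step 6**
Reactants: 10 (S)-4-benzyl-3-{2-[5-bromo-3-methoxy-2-(methoxymethoxy)phenyl]acetyl}-1,3-oxazolidin-2-one; 11 4-(benzyloxy)-3-methoxybenzaldehyde
Product: 13 (S)-4-benzyl-3-{(2S,3S)-3-[4-(benzyloxy)-3-methoxyphenyl]-2-[5-bromo-3-methoxy-2-(methoxymethoxy)phenyl]-3-hydroxypropanoyl}-1,3-oxazolidin-2-one, via Z-dibutylboron enolate 12 (not isolated)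
Conditions: Bu2BOTf, iPr2NEt, CH2Cl2, −78 → 0 °C; 11, −78 → 0 °C; pH 7 buffer, MeOH, 30% H2O2, 0 °C
Reagents that add atoms: none
Why: Evans syn-aldol reaction, the Z-boron enolate reacting through a closed Zimmerman–Traxler chair on the face away from the auxiliary benzyl group, which should set the α-carbon as S (the future dihydrobenzofuran C3) and the carbinol as S, only the former having to persist.

**Step 7**
Reactants: 13 the syn-aldol imide
Product: 14 (1S,2R)-1-[4-(benzyloxy)-3-methoxyphenyl]-2-[5-bromo-3-methoxy-2-(methoxymethoxy)phenyl]propane-1,3-diol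
Conditions: LiBH4, THF/H2O, 0 °C
Reagents that add atoms: none
Why: Reductive cleavage of the N-acyl oxazolidinone by borohydride releases the auxiliary and gives the primary alcohol; the benzylic α-centre should not epimerise under these mild conditions and the aryl bromide, MOM and benzyl ethers are inert.

**Step 8**
Reactants: 14 the MOM-protected 1,3-diol
Product: 16 [(2S,3R)-2-[4-(benzyloxy)-3-methoxyphenyl]-5-bromo-7-methoxy-2,3-dihydro-1-benzofuran-3-yl]methanol, via free phenol triol 15 (not isolated)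
Conditions: 3 M aq. HCl, MeOH/THF, 50 °C
Reagents that add atoms: none
Why: Acid removes the MOM group (methanol takes up the formaldehyde) and the para-alkoxybenzylic carbinol then undergoes SN1-type 5-exo etherification by the ortho phenol, the reversible closure placing the C2 aryl group trans to the fixed C3 hydroxymethyl group so that C2 should be set as S under thermodynamic control.

**Step 9**
Reactants: 16 the dihydrobenzofuran methanol
Product: 17 {[(2S,3R)-2-[4-(benzyloxy)-3-methoxyphenyl]-5-bromo-7-methoxy-2,3-dihydro-1-benzofuran-3-yl]methoxy}(tert-butyl)dimethylsilane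
Conditions: TBSCl, imidazole, DMF, rt
Reagents that add atoms: tert-butyldimethylsilyl chloride, CC(C)(C)[Si](C)(C)Cl
Why: Silylation of the only free (primary) hydroxyl gives an ether that is stable to organolithium, alkoxide and carbonate bases.

**Step 10**
Reactants: 17 the bromo silyl ether
Product: 19 (2S,3R)-2-[4-(benzyloxy)-3-methoxyphenyl]-3-{[(tert-butyldimethylsilyl)oxy]methyl}-7-methoxy-2,3-dihydro-1-benzofuran-5-carbaldehyde (DBF–CHO), via aryllithium 18 (not isolated)
Conditions: n-BuLi, THF, −78 °C; DMF, −78 → 0 °C; aq. NH4Cl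
Reagents that add atoms: N,N-dimethylformamide, CN(C)C=O
Why: Bromine–lithium exchange, much faster at −78 °C than any benzylic deprotonation, followed by Bouveault-type formylation of the aryllithium with DMF.

**Step 11**
Reactants: 19 DBF–CHO; 20 dimethyl succinate
Product: 22 (E)-4-DBF-3-(methoxycarbonyl)but-3-enoic acid, via paraconate ester 21 (not isolated)
Conditions: NaOMe, MeOH, reflux; then 1 M HCl to pH 3, 0 °C
Reagents that add atoms: none
Why: Stobbe condensation, in which aldol addition, lactonisation onto the distal ester and E1cB ring opening leave the conjugated methyl ester and free the CH2CO2H arm, giving mainly the E alkene.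

**Step 12**
Reactants: 22 the Stobbe half-ester
Product: 23 (3R)-4-DBF-3-(methoxycarbonyl)butanoic acid
Conditions: [Rh(cod)((S,S)-Et-DuPHOS)]BF4 (1 mol%), NaOMe (10 mol%), H2 (5 atm), MeOH, rt
Reagents that add atoms: none
Why: Rhodium–bisphospholane asymmetric hydrogenation of a β-aryl itaconate half-ester, the carboxylate and alkene chelating the metal so that the C2-symmetric ligand selects the alkene face and should set the new centre as R, with benzyl and silyl ethers untouched by the cationic catalyst.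

**Step 13**
Reactants: 23 the (R)-succinate half-ester
Product: 24 methyl (2R)-2-(DBF-methyl)-4-[methoxy(methyl)amino]-4-oxobutanoate
Conditions: MeNHOMe·HCl, EDC·HCl, HOBt, iPr2NEt, CH2Cl2, 0 °C → rt
Reagents that add atoms: N,O-dimethylhydroxylamine hydrochloride, CNOC.Cl
Why: Carbodiimide amide coupling at the unbranched acid, which is two bonds away from the stereocentre and so cannot racemise it.

**Step 14**
Reactants: 24 the Weinreb amide ester; 25 1-(benzyloxy)-4-bromo-2-methoxybenzene
Product: 27 methyl (2R)-4-[4-(benzyloxy)-3-methoxyphenyl]-2-(DBF-methyl)-4-oxobutanoate, via arylmagnesium bromide 26 (not isolated)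
Conditions: 25, Mg, THF, reflux; then added to 24, THF, −20 → 0 °C; aq. NH4Cl
Reagents that add atoms: none
Why: Weinreb ketone synthesis, the aryl Grignard acylating at the N-methoxy-N-methylamide, which cannot over-add, faster than at the hindered α-branched methyl ester at low temperature.

**Step 15**
Reactants: 27 the γ-keto ester; 28 formaldehyde
Product: 30 (3R,4R)-4-[4-(benzyloxy)-3-methoxybenzoyl]-3-(DBF-methyl)oxolan-2-one, via hydroxymethyl ketone 29 (not isolated)
Conditions: 28 (37% aq., 1.5 equiv), K2CO3 (30 mol%), MeOH/THF/H2O, 0 °C → rt; then 1 M HCl to pH 3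
Reagents that add atoms: none
Why: K2CO3 reversibly enolises the ketone toward its only alpha carbon (C3 of the butanoate; the other flank is aryl), and the enolate adds to formaldehyde in an aldol reaction that forms the C3–CH2OH bond of 29. The primary alkoxide then attacks the methyl ester in a 5-exo-trig addition–elimination, expelling methoxide and closing the γ-butyrolactone (O1–C2 bond). The closest known reaction type is the base-mediated hydroxymethylation–lactonisation of 3-aroylpropionic acids and esters with formaldehyde to β-aroyl-γ-butyrolactones. The new stereocentre (lactone C4) stays enolisable and should equilibrate under the carbonate to the trans arrangement relative to the fixed (R)-C3 arylmethyl group, i.e. thermodynamic control by the existing centre. The step needs enolisation at the ketone alpha carbon and not at the ester alpha carbon, which the gap of several pKa units between an aryl ketone and an ester secures with a carbonate base, so the centre set in step 12 should be untouched. Over-hydroxymethylation and dehydration to the alpha-methylene ketone are limited by the small excess of formaldehyde, the low temperature and the fast intramolecular acylation, and the acidic quench relactonises any ring-opened hydroxy acid.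

**Step 16**
Reactants: 30 the trans keto lactone
Product: 31 (3R,4R)-4-{(R)-[4-(benzyloxy)-3-methoxyphenyl](hydroxy)methyl}-3-(DBF-methyl)oxolan-2-one
Conditions: RuCl[(R,R)-TsDPEN](p-cymene) (2 mol%), HCO2H/Et3N (5:2), CH2Cl2, 30 °C
Reagents that add atoms: none
Why: Noyori asymmetric transfer hydrogenation, the (R,R)-TsDPEN ruthenium catalyst being expected to deliver hydride to the Si face of the aryl ketone (as acetophenone gives the (R)-alcohol with this antipode) and so set the carbinol as R under catalyst control, while the weakly acidic medium should leave the trans lactone centres and the silyl and benzyl ethers alone.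

**Step 17**
Reactants: 31 the silyl-protected carbinol
Product: 32 (3R,4R)-4-{(R)-[4-(benzyloxy)-3-methoxyphenyl](hydroxy)methyl}-3-{[(2S,3R)-2-[4-(benzyloxy)-3-methoxyphenyl]-3-(hydroxymethyl)-7-methoxy-2,3-dihydro-1-benzofuran-5-yl]methyl}oxolan-2-one
Conditions: Bu4NF, AcOH (1:1), THF, 0 °C → rt
Reagents that add atoms: none
Why: Fluoride cleavage of the primary silyl ether, buffered with acetic acid so that neither translactonisation onto the secondary hydroxyl nor ionisation of the para-alkoxybenzylic alcohol should occur.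

**Step 18**
Reactants: 32 the bis-benzyl ether
Product: 33 (3R,4R)-4-[(R)-hydroxy(4-hydroxy-3-methoxyphenyl)methyl]-3-{[(2S,3R)-2-(4-hydroxy-3-methoxyphenyl)-3-(hydroxymethyl)-7-methoxy-2,3-dihydro-1-benzofuran-5-yl]methyl}oxolan-2-one (target)
Conditions: H2 (1 atm), 10% Pd/C, EtOAc, rt, stopped at full debenzylation
Reagents that add atoms: none
Why: Hydrogenolysis of the two aryl benzyl ethers over palladium on carbon in a neutral aprotic solvent, where the benzylic alcohol and the dihydrobenzofuran C2–O bond should be cleaved much more slowly in the absence of acid.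

**Compound list**
1 | 4-bromo-2-methoxyphenol | COc1cc(Br)ccc1O | starting material
2 | allyl bromide | C=CCBr | starting material
3 | 1-(allyloxy)-4-bromo-2-methoxybenzene | C=CCOc1ccc(Br)cc1OC | intermediate
4 | 2-allyl-4-bromo-6-methoxyphenol | C=CCc1cc(Br)cc(OC)c1O | intermediate
5 | 1-allyl-5-bromo-3-methoxy-2-(methoxymethoxy)benzene | C=CCc1cc(Br)cc(OC)c1OCOC | intermediate
6 | 2-[5-bromo-3-methoxy-2-(methoxymethoxy)phenyl]acetaldehyde (not isolated) | O=CCc1cc(Br)cc(OC)c1OCOC | intermediate
7 | 2-[5-bromo-3-methoxy-2-(methoxymethoxy)phenyl]acetic acid | OC(=O)Cc1cc(Br)cc(OC)c1OCOC | intermediate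
8 | (S)-4-benzyl-1,3-oxazolidin-2-one | O=C1OC[C@H](Cc2ccccc2)N1 | starting material
9 | 2-[5-bromo-3-methoxy-2-(methoxymethoxy)phenyl]acetic pivalic anhydride (not isolated) | CC(C)(C)C(=O)OC(=O)Cc1cc(Br)cc(OC)c1OCOC | intermediate
10 | (S)-4-benzyl-3-{2-[5-bromo-3-methoxy-2-(methoxymethoxy)phenyl]acetyl}-1,3-oxazolidin-2-one | COCOc1c(CC(=O)N2[C@@H](Cc3ccccc3)COC2=O)cc(Br)cc1OC | intermediate
11 | 4-(benzyloxy)-3-methoxybenzaldehyde | COc1cc(C=O)ccc1OCc1ccccc1 | starting material
12 | Z-dibutylboron enolate of 10 (not isolated) | CCCCB(CCCC)O/C(=C\c1cc(Br)cc(OC)c1OCOC)N1[C@@H](Cc2ccccc2)COC1=O | intermediate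
13 | (S)-4-benzyl-3-{(2S,3S)-3-[4-(benzyloxy)-3-methoxyphenyl]-2-[5-bromo-3-methoxy-2-(methoxymethoxy)phenyl]-3-hydroxypropanoyl}-1,3-oxazolidin-2-one | O=C1OC[C@H](Cc2ccccc2)N1C(=O)[C@@H](c1cc(Br)cc(OC)c1OCOC)[C@H](O)c1ccc(OCc2ccccc2)c(OC)c1 | intermediate
14 | (1S,2R)-1-[4-(benzyloxy)-3-methoxyphenyl]-2-[5-bromo-3-methoxy-2-(methoxymethoxy)phenyl]propane-1,3-diol | OC[C@@H](c1cc(Br)cc(OC)c1OCOC)[C@H](O)c1ccc(OCc2ccccc2)c(OC)c1 | intermediate
15 | (1S,2R)-1-[4-(benzyloxy)-3-methoxyphenyl]-2-(5-bromo-2-hydroxy-3-methoxyphenyl)propane-1,3-diol (not isolated) | OC[C@@H](c1cc(Br)cc(OC)c1O)[C@H](O)c1ccc(OCc2ccccc2)c(OC)c1 | intermediate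
16 | [(2S,3R)-2-[4-(benzyloxy)-3-methoxyphenyl]-5-bromo-7-methoxy-2,3-dihydro-1-benzofuran-3-yl]methanol | COc1cc([C@H]2Oc3c(OC)cc(Br)cc3[C@@H]2CO)ccc1OCc1ccccc1 | intermediate
17 | TBS ether of 16 | COc1cc([C@H]2Oc3c(OC)cc(Br)cc3[C@@H]2CO[Si](C)(C)C(C)(C)C)ccc1OCc1ccccc1 | intermediate
18 | DBF-lithium (5-lithio derivative of 17, not isolated) | COc1cc([C@H]2Oc3c(OC)cc([Li])cc3[C@@H]2CO[Si](C)(C)C(C)(C)C)ccc1OCc1ccccc1 | intermediate
19 | DBF–CHO, (2S,3R)-2-[4-(benzyloxy)-3-methoxyphenyl]-3-(TBS-oxymethyl)-7-methoxy-2,3-dihydro-1-benzofuran-5-carbaldehyde | COc1cc([C@H]2Oc3c(OC)cc(C=O)cc3[C@@H]2CO[Si](C)(C)C(C)(C)C)ccc1OCc1ccccc1 | intermediate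
20 | dimethyl succinate | COC(=O)CCC(=O)OC | starting material
21 | methyl 2-DBF-5-oxooxolane-3-carboxylate (diastereomer mixture, not isolated) | COc1cc([C@H]2Oc3c(OC)cc(C4OC(=O)CC4C(=O)OC)cc3[C@@H]2CO[Si](C)(C)C(C)(C)C)ccc1OCc1ccccc1 | intermediate
22 | (E)-4-DBF-3-(methoxycarbonyl)but-3-enoic acid | COc1cc([C@H]2Oc3c(OC)cc(/C=C(\CC(=O)O)C(=O)OC)cc3[C@@H]2CO[Si](C)(C)C(C)(C)C)ccc1OCc1ccccc1 | intermediate
23 | (3R)-4-DBF-3-(methoxycarbonyl)butanoic acid | COc1cc([C@H]2Oc3c(OC)cc(C[C@@H](C(=O)OC)CC(=O)O)cc3[C@@H]2CO[Si](C)(C)C(C)(C)C)ccc1OCc1ccccc1 | intermediate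
24 | methyl (2R)-2-(DBF-methyl)-4-[methoxy(methyl)amino]-4-oxobutanoate | COc1cc([C@H]2Oc3c(OC)cc(C[C@@H](C(=O)OC)CC(=O)N(C)OC)cc3[C@@H]2CO[Si](C)(C)C(C)(C)C)ccc1OCc1ccccc1 | intermediate
25 | 1-(benzyloxy)-4-bromo-2-methoxybenzene | COc1cc(Br)ccc1OCc1ccccc1 | starting material
26 | [4-(benzyloxy)-3-methoxyphenyl]magnesium bromide (not isolated) | COc1cc([Mg]Br)ccc1OCc1ccccc1 | intermediate
27 | methyl (2R)-4-[4-(benzyloxy)-3-methoxyphenyl]-2-(DBF-methyl)-4-oxobutanoate | COc1cc([C@H]2Oc3c(OC)cc(C[C@@H](C(=O)OC)CC(=O)c4ccc(OCc5ccccc5)c(OC)c4)cc3[C@@H]2CO[Si](C)(C)C(C)(C)C)ccc1OCc1ccccc1 | intermediate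
28 | formaldehyde | C=O | starting material
29 | methyl (2R)-4-[4-(benzyloxy)-3-methoxyphenyl]-2-(DBF-methyl)-3-(hydroxymethyl)-4-oxobutanoate (both C3 epimers, not isolated) | COc1cc([C@H]2Oc3c(OC)cc(C[C@@H](C(=O)OC)C(CO)C(=O)c4ccc(OCc5ccccc5)c(OC)c4)cc3[C@@H]2CO[Si](C)(C)C(C)(C)C)ccc1OCc1ccccc1 | intermediate
30 | (3R,4R)-4-[4-(benzyloxy)-3-methoxybenzoyl]-3-(DBF-methyl)oxolan-2-one | COc1cc([C@H]2Oc3c(OC)cc(C[C@H]4C(=O)OC[C@@H]4C(=O)c4ccc(OCc5ccccc5)c(OC)c4)cc3[C@@H]2CO[Si](C)(C)C(C)(C)C)ccc1OCc1ccccc1 | intermediate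
31 | (3R,4R)-4-{(R)-[4-(benzyloxy)-3-methoxyphenyl](hydroxy)methyl}-3-(DBF-methyl)oxolan-2-one | COc1cc([C@H]2Oc3c(OC)cc(C[C@H]4C(=O)OC[C@@H]4[C@@H](O)c4ccc(OCc5ccccc5)c(OC)c4)cc3[C@@H]2CO[Si](C)(C)C(C)(C)C)ccc1OCc1ccccc1 | intermediate
32 | desilylated bis-benzyl ether of the target (name as in step 17) | COc1cc([C@H]2Oc3c(OC)cc(C[C@H]4C(=O)OC[C@@H]4[C@@H](O)c4ccc(OCc5ccccc5)c(OC)c4)cc3[C@@H]2CO)ccc1OCc1ccccc1 | intermediate
33 | (3R,4R)-4-[(R)-hydroxy(4-hydroxy-3-methoxyphenyl)methyl]-3-{[(2S,3R)-2-(4-hydroxy-3-methoxyphenyl)-3-(hydroxymethyl)-7-methoxy-2,3-dihydro-1-benzofuran-5-yl]methyl}oxolan-2-one | COc1cc([C@H]2Oc3c(OC)cc(C[C@H]4C(=O)OC[C@@H]4[C@@H](O)c4ccc(O)c(OC)c4)cc3[C@@H]2CO)ccc1O | target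

**Step count**
Total steps: 18. Longest linear sequence: 18 steps (1 → 33); the aryl Grignard reagent is made within step 14.

**Steps most likely to fail**

Step 15 (key step). The aldol adduct may dehydrate to the alpha-methylene ketone faster than it lactonises; double-bond migration would then erase the C3 centre, and a second hydroxymethylation at the still enolisable lactone C4 may compete. Fallback, setting out from 27 and returning at 30: the ketone would be converted with Me3SiOTf/Et3N (CH2Cl2, 0 °C) into the Z-trimethylsilyl enol ether F1. A Mukaiyama aldol with aqueous formaldehyde catalysed by Yb(OTf)3 in THF/H2O should then give hydroxymethyl ketone 29 with no base present. Lactonisation with pyridinium p-toluenesulfonate in warm toluene and a brief DBU equilibration to the trans isomer would give 30.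

Step 16. Facial selectivity may be poor if the catalyst's preference is mismatched with the Felkin–Anh preference of the adjacent lactone centre, and turnover may be slow at the hindered, electron-rich ketone. Fallback, setting out from 30 and returning at 31: substrate-controlled reduction with LiBH(s-Bu)3 (THF, −78 °C) should give the epimeric (S)-carbinol F2. Mitsunobu inversion with chloroacetic acid (PPh3, DIAD, toluene, 0 °C) would give the (R)-chloroacetate F3, and thiourea/NaHCO3 in ethanol would remove the chloroacetyl group under near-neutral conditions to give 31.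

Step 18. Over-reduction may occur: hydrogenolysis of the para-oxygenated benzylic C–OH bond and of the benzylic C2–O bond of the dihydrobenzofuran while the benzyl ethers are being cleaved. Fallback, setting out from 30 and returning at 33: the benzyl ethers would be hydrogenolysed at the ketone stage, where no benzylic alcohol exists (H2, Pd/C, EtOAc), to the bis-phenol keto lactone F4. The phenols would be silylated (TBSCl, imidazole, DMF) to the tris-silyl keto lactone F5, and the transfer hydrogenation of step 16 applied to give the tris-silyl carbinol F6. Global desilylation with Bu4NF/AcOH in THF would then give 33 without any hydrogenolysis in the presence of the carbinol.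

**Further compounds**
F1 | step 15 | methyl (2R,3Z)-4-[4-(benzyloxy)-3-methoxyphenyl]-2-(DBF-methyl)-4-[(trimethylsilyl)oxy]but-3-enoate | COc1cc([C@H]2Oc3c(OC)cc(C[C@@H](C(=O)OC)/C=C(\O[Si](C)(C)C)c4ccc(OCc5ccccc5)c(OC)c4)cc3[C@@H]2CO[Si](C)(C)C(C)(C)C)ccc1OCc1ccccc1
F2 | step 16 | (3R,4R)-4-{(S)-[4-(benzyloxy)-3-methoxyphenyl](hydroxy)methyl}-3-(DBF-methyl)oxolan-2-one | COc1cc([C@H]2Oc3c(OC)cc(C[C@H]4C(=O)OC[C@@H]4[C@H](O)c4ccc(OCc5ccccc5)c(OC)c4)cc3[C@@H]2CO[Si](C)(C)C(C)(C)C)ccc1OCc1ccccc1
F3 | step 16 | (R)-[4-(benzyloxy)-3-methoxyphenyl][(3R,4R)-4-(DBF-methyl)-5-oxooxolan-3-yl]methyl chloroacetate | COc1cc([C@H]2Oc3c(OC)cc(C[C@H]4C(=O)OC[C@@H]4[C@@H](OC(=O)CCl)c4ccc(OCc5ccccc5)c(OC)c4)cc3[C@@H]2CO[Si](C)(C)C(C)(C)C)ccc1OCc1ccccc1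
F4 | step 18 | (3R,4R)-4-(4-hydroxy-3-methoxybenzoyl)-3-{[(2S,3R)-2-(4-hydroxy-3-methoxyphenyl)-3-(TBS-oxymethyl)-7-methoxy-2,3-dihydro-1-benzofuran-5-yl]methyl}oxolan-2-one | COc1cc([C@H]2Oc3c(OC)cc(C[C@H]4C(=O)OC[C@@H]4C(=O)c4ccc(O)c(OC)c4)cc3[C@@H]2CO[Si](C)(C)C(C)(C)C)ccc1O
F5 | step 18 | tris-TBS keto lactone (both phenols and the primary alcohol silylated) | COc1cc([C@H]2Oc3c(OC)cc(C[C@H]4C(=O)OC[C@@H]4C(=O)c4ccc(O[Si](C)(C)C(C)(C)C)c(OC)c4)cc3[C@@H]2CO[Si](C)(C)C(C)(C)C)ccc1O[Si](C)(C)C(C)(C)C
F6 | step 18 | tris-TBS (R)-carbinol lactone | COc1cc([C@H]2Oc3c(OC)cc(C[C@H]4C(=O)OC[C@@H]4[C@@H](O)c4ccc(O[Si](C)(C)C(C)(C)C)c(OC)c4)cc3[C@@H]2CO[Si](C)(C)C(C)(C)C)ccc1O[Si](C)(C)C(C)(C)C
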